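The data come from a simulation from invented constants, and the scatter is random.

The percent in these tables is percent of the solid substrate charged, and that unit hides the molar amount. The flask is a slurry, and I took the pace in its solution to be independent of how much solid lay beneath, as long as solid remained.

| setting | Monday's | Thursday's | Wednesday's | flask |
|---|---|---|---|---|
| solid substrate | 1.5 M | 1.5 M | 2.2 M | 1.5 M |
| reagent | 1.1 M | 1.7 M | 2.25 M | 2.25 M |
| remark | run made earlier | run made earlier | run made earlier |  |
| time |  |  |  | 5.0 min |

| Monday's: time / min | Monday's: target / % | Thursday's: time / min | Thursday's: target / % | Wednesday's: time / min | Wednesday's: target / % |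
|---|---|---|---|---|---|
| 1.50 | 0 | 0.833 | 0 | 1.50 | 0 |
| 3.00 | 2.2 | 2.00 | 1.4 | 3.00 | 3.5 |
| 5.00 | 5.0 | 4.00 | 6.9 | 5.00 | 6.5 |
| 6.00 | 5.8 | 6.00 | 9.6 | 6.00 | 7.7 |

(each reading ± 1 percentage point)

- solid, in amounts per volume of the solution: solid substrate
- the numbers in the tables scatter with a standard deviation of 1 percentage point
- at the start none of the solid substrate is in solution

- elm: doubling the dissolution coefficient of the solid substrate, all else as stated
- cedar: doubling the amount of reagent, all else as stated
- ash: doubling the solubility of the solid substrate, all else as stated

- target at 5.0 min, in percent of the solid substrate charged
- the change that raises the amount of target at 5.0 min, in percent of the solid substrate charged most ("none" if none brings more than 2 percentage points) (elm / cedar / ash / none)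
- amount of target at 5.0 min, in percent of the solid substrate charged, after cedar

Wednesday's run had the flask's reagent, 2.25 M, and more solid substrate. Its reading at 5.00 min was 6.5%, which is 0.143 M of target, and nearly all of its charge was still unreacted. So I spread that same molar amount over the flask's smaller charge. The number that does this is the charge ratio, Wednesday's charge over the flask's charge: 1.47. It says how many times a Wednesday percentage grows on the flask's scale. It gave 9.53%, and it stretched the scatter to 1.5 percentage points.

Was one number enough? Monday's run had the flask's charge and a reading at the same time, but less reagent. Its 5.0%, scaled in proportion to reagent, gave 10.2%. That lay 0.67 points from my figure, less than the stretched scatter.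

The forecast gave 10%, between 8.5% and 11.5%, and 18% after cedar, and said “ash should edge out cedar”.

The flask gave 9.23%, with ash best at a gain of 17 points and 13.7% after cedar. At 5.00 min it still held 80.0% of its charge as solid substrate. Divided by the charge ratio, the result was 6.28% on Wednesday's scale, within one standard deviation of the reading.

    solid substrate ⇌ starting material, rate k1*(cs1 - [starting material]) while solid is left; crystals form when [starting material] > cs1 (solubility = 0.250 M, k = 0.00795 /s)
    starting material + reagent → target, rate k2*[starting material]^2*[reagent] (k = 0.0123 /M²/s)
    target → over-reaction product (k = 2.73 × 10⁻⁵ /s)

The neighbouring flask is the same flask read at 3.0 min. Wednesday's 3.5% at 3.00 min, times the charge ratio, gave 5.15%. The computed neighbouring flask gave 4.03%.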